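**Assumption:** with the ring numbered as cyclohexa-2,4-dien-1-yl, the target is the (1S,6S) isomer with an (E) side chain; compounds 1, 2, 6 and 7 are bought, and the antipode of the chiral acid that gives (1S,6S) is fixed by a first small-scale run (both antipodes are commercial).

## Retrosynthetic overview
- Target ⇐ thermal disrotatory 6π-electrocyclisation of the 4Z isomer of the all-E tetraenone-pyrone (the presumed linear polypropionate precursor), formed in the same flask by sensitised E→Z isomerisation inside a chiral acid complex. The cyclohexadiene ring is formed last and both stereocentres are set in this one event.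
- All-E tetraenone ⇐ aldol condensation of 6-ethyl-2-methoxy-3,5-dimethyl-4-pyranone with a C12 keto-trienal.
- Pyrone ring (formed first) ⇐ lactonisation of a 3,5-diketo ester (triketide cyclisation), then O-methylation.
- Keto-trienal ⇐ methylglyoxal plus three iterative Wittig propionate homologations.

## Route

Step 1
Reactants: 1 methyl 2-methyl-3-oxopentanoate (racemic); 2 N-methoxy-N-methylpropanamide
Product: 3 methyl 2,4-dimethyl-3,5-dioxoheptanoate (diastereomer/tautomer mixture)
Conditions: NaH, THF, 0 °C; n-BuLi, −20 °C; 2, −78 → 0 °C; aq. HCl work-up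
Reagents that add atoms: none
Why: γ-acylation of the β-keto ester dianion (Claisen-type C-acylation), where the Weinreb amide stops at the ketone stage; the stereocentres of 3 are lost in step 2.

Step 2
Reactants: 3 methyl 2,4-dimethyl-3,5-dioxoheptanoate
Product: 4 6-ethyl-4-hydroxy-3,5-dimethyl-2H-pyran-2-one
Conditions: DBU (1.5 equiv), PhMe, 80 °C
Reagents that add atoms: none
Why: base-mediated enol-lactonisation of the triketide with loss of methanol, the laboratory counterpart of the polyketide pyrone cyclisation.

Step 3
Reactants: 4 6-ethyl-4-hydroxy-3,5-dimethyl-2H-pyran-2-one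
Product: 5 6-ethyl-2-methoxy-3,5-dimethyl-4H-pyran-4-one
Conditions: MeOTf (1.2 equiv), CH2Cl2, rt; then sat. aq. NaHCO3
Reagents that add atoms: methyl trifluoromethanesulfonate, COS(=O)(=O)C(F)(F)F
Why: kinetic O-methylation at the lactone carbonyl oxygen gives the 2-methoxy-4-hydroxypyrylium ion, which loses a proton to the α-methoxy-γ-pyrone (hard-electrophile pyrone methylation).

Step 4
Reactants: 6 methylglyoxal (40 % aqueous); 7 2-(triphenylphosphoranylidene)propanal
Product: 8 (2E)-2-methyl-4-oxopent-2-enal
Conditions: CH2Cl2/H2O, rt, 16 h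
Reagents that add atoms: none
Why: Wittig olefination with a stabilised formyl ylide, which attacks only the far more electrophilic aldehyde of the 1,2-dicarbonyl and gives the (E)-trisubstituted enal.

Step 5
Reactants: 8 (2E)-2-methyl-4-oxopent-2-enal; 7 2-(triphenylphosphoranylidene)propanal
Product: 9 (2E,4E)-2,4-dimethyl-6-oxohepta-2,4-dienal
Conditions: PhMe, 60 °C, dark
Reagents that add atoms: none
Why: iterative E-selective Wittig propionate homologation; the ketone is inert to the stabilised ylide and the product dienal is less electrophilic than 8, which limits over-homologation.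

Step 6
Reactants: 9 (2E,4E)-2,4-dimethyl-6-oxohepta-2,4-dienal; 7 2-(triphenylphosphoranylidene)propanal
Product: 10 (2E,4E,6E)-2,4,6-trimethyl-8-oxonona-2,4,6-trienal
Conditions: PhMe, 90 °C, dark
Reagents that add atoms: none
Why: third E-selective Wittig homologation of the same kind, stopped at one addition by using 1.05 equiv of ylide.

Step 7
Reactants: 5 6-ethyl-2-methoxy-3,5-dimethyl-4H-pyran-4-one; 10 (2E,4E,6E)-2,4,6-trimethyl-8-oxonona-2,4,6-trienal
Product: 13 2-methoxy-3,5-dimethyl-6-[(2E,4E,6E,8E)-4,6,8-trimethyl-10-oxoundeca-2,4,6,8-tetraen-2-yl]-4H-pyran-4-one, via lithium aldolate 11 (not isolated), via allylic mesylate 12 (not isolated)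
Conditions: LiHMDS (1.05 equiv), THF, −78 °C; 10, −78 °C; MsCl, −78 → 0 °C; DBU, rt, dark
Reagents that add atoms: none
Why: vinylogous aldol addition of the lithiated 6-ethylpyrone to the aldehyde (faster at −78 °C than attack on or deprotonation of the enone), then E1cB elimination of the mesylate to the conjugated (E)-alkene; the transient stereocentres of 11 and 12 are destroyed.

Step 8
Reactants: 13 2-methoxy-3,5-dimethyl-6-[(2E,4E,6E,8E)-4,6,8-trimethyl-10-oxoundeca-2,4,6,8-tetraen-2-yl]-4H-pyran-4-one
Product: 15 2-methoxy-3,5-dimethyl-6-[(1S,6S)-1,3,5-trimethyl-6-[(2E)-4-oxopent-2-en-2-yl]cyclohexa-2,4-dien-1-yl]-4H-pyran-4-one, via 4Z-tetraenone 14 (not isolated)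
Conditions: TRIP (1.1 equiv, recovered) of the handedness that delivers (1S,6S)-15, Ru(bpy)3(PF6)2 (2 mol %), degassed CH2Cl2 (0.02 M), 450 nm LED, 40 °C, Ar; then SiO2 chromatography
Reagents that add atoms: none
Why: Proposed new method: triplet energy transfer from the sensitiser (ET about 46 kcal/mol, above the tetraenone but below the cyclohexadiene and enone of 15, so the product is not re-excited) scrambles the polyene geometry, and only the 4Z isomer 14 is drained by an irreversible thermal disrotatory 6π-electrocyclisation of its C2–C7 triene, which puts the two outside groups (pyrone and enone arm) cis and so gives the 1,6-cis relative configuration, while closure of the C4–C9 triene is disfavoured because it would break the enone conjugation; the absolute sense is to come from hydrogen bonding of the strongly basic γ-pyrone carbonyl of every substrate molecule to the confined chiral phosphoric acid, so that the pyrone swinging at C1 sits in the chiral pocket and the two helical boat transition states become diastereomeric; closest known reaction types are the light- or Pd-mediated isomerisation/6π cascades of related pyrone polyenes (racemic) and chiral-Brønsted-acid-controlled 6π-electrocyclisations and Nazarov cyclisations; the level of ee is the open risk.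

## Compound list
1 | methyl 2-methyl-3-oxopentanoate (racemic) | CCC(=O)C(C)C(=O)OC | starting material
2 | N-methoxy-N-methylpropanamide | CCC(=O)N(C)OC | starting material
3 | methyl 2,4-dimethyl-3,5-dioxoheptanoate (diastereomer mixture) | CCC(=O)C(C)C(=O)C(C)C(=O)OC | intermediate
4 | 6-ethyl-4-hydroxy-3,5-dimethyl-2H-pyran-2-one | CCC1=C(C)C(O)=C(C)C(=O)O1 | intermediate
5 | 6-ethyl-2-methoxy-3,5-dimethyl-4H-pyran-4-one | CCc1oc(OC)c(C)c(=O)c1C | intermediate
6 | methylglyoxal | CC(=O)C=O | starting material
7 | 2-(triphenylphosphoranylidene)propanal | CC(C=O)=P(c1ccccc1)(c1ccccc1)c1ccccc1 | starting material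
8 | (2E)-2-methyl-4-oxopent-2-enal | O=C/C(C)=C/C(C)=O | intermediate
9 | (2E,4E)-2,4-dimethyl-6-oxohepta-2,4-dienal | O=C/C(C)=C/C(C)=C/C(C)=O | intermediate
10 | (2E,4E,6E)-2,4,6-trimethyl-8-oxonona-2,4,6-trienal | O=C/C(C)=C/C(C)=C/C(C)=C/C(C)=O | intermediate
11 | lithium (4E,6E,8E)-2-(6-methoxy-3,5-dimethyl-4-oxo-4H-pyran-2-yl)-4,6,8-trimethyl-10-oxoundeca-4,6,8-trien-3-olate (diastereomer mixture) | COc1oc(C(C)C([O-])/C(C)=C/C(C)=C/C(C)=C/C(C)=O)c(C)c(=O)c1C.[Li+] | intermediate (not isolated)
12 | (4E,6E,8E)-2-(6-methoxy-3,5-dimethyl-4-oxo-4H-pyran-2-yl)-4,6,8-trimethyl-10-oxoundeca-4,6,8-trien-3-yl methanesulfonate (diastereomer mixture) | COc1oc(C(C)C(OS(C)(=O)=O)/C(C)=C/C(C)=C/C(C)=C/C(C)=O)c(C)c(=O)c1C | intermediate (not isolated)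
13 | 2-methoxy-3,5-dimethyl-6-[(2E,4E,6E,8E)-4,6,8-trimethyl-10-oxoundeca-2,4,6,8-tetraen-2-yl]-4H-pyran-4-one | COc1oc(/C(C)=C/C(C)=C/C(C)=C/C(C)=C/C(C)=O)c(C)c(=O)c1C | intermediate
14 | 2-methoxy-3,5-dimethyl-6-[(2E,4Z,6E,8E)-4,6,8-trimethyl-10-oxoundeca-2,4,6,8-tetraen-2-yl]-4H-pyran-4-one | COc1oc(/C(C)=C/C(C)=C\C(C)=C\C(C)=C\C(C)=O)c(C)c(=O)c1C | intermediate (not isolated)
15 | 2-methoxy-3,5-dimethyl-6-[(1S,6S)-1,3,5-trimethyl-6-[(2E)-4-oxopent-2-en-2-yl]cyclohexa-2,4-dien-1-yl]-4H-pyran-4-one | COc1oc([C@@]2(C)C=C(C)C=C(C)[C@H]2/C(C)=C/C(C)=O)c(C)c(=O)c1C | target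

## Step count and risks
Total step count: 8. Longest linear sequence: 5 (steps 1, 2, 3, 7, 8 or steps 4, 5, 6, 7, 8).

**Step 8 (most likely to fail: enantioselectivity, and possibly regioselectivity of the cascade).** The fallback sets out from 13 and comes back at 15. The cascade is run without the chiral acid (sensitiser and light only, 40 °C). This gives the racemate, that is 15 together with its mirror image, the (1R,6R)-cyclohexadienyl pyrone F1. The two are separated by preparative chiral SFC on an amylose-type phase and 15 is collected. This replaces asymmetric induction by resolution, costs at most half the material, and also serves to upgrade a partial ee from the main step.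

**Step 7 (the lithiated pyrone may deprotonate or attack the methyl enone of 10).** The fallback sets out from 5 and comes back at 12. The lithiated pyrone is silylated on oxygen (LiHMDS, then TBSCl) to the silyl dienol ether tert-butyl[(2-ethylidene-6-methoxy-3,5-dimethyl-2H-pyran-4-yl)oxy]dimethylsilane F2. F2 is added to 10 in a BF3·OEt2-mediated vinylogous Mukaiyama aldol reaction, which is non-basic and aldehyde-selective. Aqueous work-up gives the free aldol, the β-hydroxy pyrone 6-[(4E,6E,8E)-3-hydroxy-4,6,8-trimethyl-10-oxoundeca-4,6,8-trien-2-yl]-2-methoxy-3,5-dimethyl-4H-pyran-4-one F3. Mesylation (MsCl, Et3N) gives 12, and the DBU elimination of step 7 follows.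

**Step 4 (aqueous, oligomeric methylglyoxal and a sensitive, volatile product).** The fallback sets out from 7 and comes back at 8. It is a tandem oxidation–Wittig reaction: hydroxyacetone is oxidised with activated MnO2 in refluxing CH2Cl2 in the presence of 7, so that anhydrous 6 is trapped by the ylide as it forms. No new isolable compound is made.

Further compounds
F1 | step 8 | 2-methoxy-3,5-dimethyl-6-[(1R,6R)-1,3,5-trimethyl-6-[(2E)-4-oxopent-2-en-2-yl]cyclohexa-2,4-dien-1-yl]-4H-pyran-4-one | COc1oc([C@]2(C)C=C(C)C=C(C)[C@@H]2/C(C)=C/C(C)=O)c(C)c(=O)c1C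
F2 | step 7 | tert-butyl[(2-ethylidene-6-methoxy-3,5-dimethyl-2H-pyran-4-yl)oxy]dimethylsilane | CC=C1OC(OC)=C(C)C(O[Si](C)(C)C(C)(C)C)=C1C
F3 | step 7 | 6-[(4E,6E,8E)-3-hydroxy-4,6,8-trimethyl-10-oxoundeca-4,6,8-trien-2-yl]-2-methoxy-3,5-dimethyl-4H-pyran-4-one (diastereomer mixture) | COc1oc(C(C)C(O)/C(C)=C/C(C)=C/C(C)=C/C(C)=O)c(C)c(=O)c1C
F0 | step 4 | none | none
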